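The target is a 20-membered diaryl ether cyclophane: ring A (resorcinol type) and ring B (hydroxyquinol type) are joined by the ether oxygen and by a saturated, unfunctionalised C14 bridge from the meta carbon of ring A to the ortho carbon of ring B. The route exploits this bridge: the macrocycle is closed at its C10–C11 bond (counted from ring A) by ring-closing olefin metathesis of an acyclic diaryl ether carrying undec-10-enyl and pent-4-enyl chains, hinged by the ether oxygen. The resulting alkene is a traceless handle, removed together with all three benzyl ethers in one final hydrogenation. The diene is assembled convergently by Ullmann ether coupling.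

Key step: step 6

Remark: the alkene of 13 is expected as an E/Z mixture; the E isomer is drawn, and both isomers should give 14 in step 7. Compounds 1, 3, 8 and 9 are taken as commercial.

Step 1
Reactants: 1 3,5-bis(benzyloxy)benzyl bromide
Product: 2 1,5-bis(benzyloxy)-2-bromo-3-(bromomethyl)benzene
Conditions: NBS (1.05 equiv), MeCN, 0 °C to rt, dark
Reagents that add atoms: N-bromosuccinimide, O=C1CCC(=O)N1Br
Why: Electrophilic aromatic bromination of the doubly activated ring should occur ortho to the bromomethyl group and para to one benzyloxy group (the site between the two ethers is more hindered), leaving the benzylic bromide and the unactivated benzyl rings untouched.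

Step 2
Reactants: 2 1,5-bis(benzyloxy)-2-bromo-3-(bromomethyl)benzene; 3 but-3-en-1-ylmagnesium bromide
Product: 4 1,5-bis(benzyloxy)-2-bromo-3-(pent-4-en-1-yl)benzene
Conditions: 3 (1.3 equiv, slow addition), Li2CuCl4 (5 mol%), THF, −78 to 0 °C
Reagents that add atoms: none
Why: Copper-catalysed Kochi-type coupling of a primary Grignard reagent with a benzylic bromide is fast at low temperature and should leave the aryl bromide intact, giving the pent-4-enyl chain (benzylic carbon plus four carbons).

Step 3
Reactants: 4 1,5-bis(benzyloxy)-2-bromo-3-(pent-4-en-1-yl)benzene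
Product: 7 2,4-bis(benzyloxy)-6-(pent-4-en-1-yl)phenol, via aryllithium 5 (not isolated), via dimethyl arylboronate 6 (not isolated)
Conditions: n-BuLi (1.05 equiv), THF, −78 °C; B(OMe)3, −78 °C to rt; then 30% H2O2, aq NaOH, 0 °C
Reagents that add atoms: hydrogen peroxide, OO
Why: Bromine–lithium exchange at −78 °C should outpace benzylic deprotonation and carbolithiation of the remote alkene, and borylation followed by oxidative aryl migration from boron to oxygen (boronate oxidation) should give the phenol without touching the isolated alkene.

Step 4
Reactants: 8 1-(benzyloxy)-3,5-dibromobenzene; 9 11-bromoundec-1-ene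
Product: 11 1-(benzyloxy)-3-bromo-5-(undec-10-en-1-yl)benzene, via undec-10-enylzinc bromide 10 (not isolated)
Conditions: 9, Zn dust, LiCl, THF, 50 °C; then 8 (3 equiv), Pd(dppf)Cl2 (3 mol%), THF, 55 °C
Reagents that add atoms: none
Why: LiCl-promoted zinc insertion into the primary bromide and Negishi coupling should give the monoalkylated arene when the symmetrical dibromide is used in excess (the surplus is recovered), with dppf suppressing β-hydride elimination and the remote terminal alkene staying inert.

Step 5
Reactants: 7 2,4-bis(benzyloxy)-6-(pent-4-en-1-yl)phenol; 11 1-(benzyloxy)-3-bromo-5-(undec-10-en-1-yl)benzene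
Product: 12 1,5-bis(benzyloxy)-2-[3-(benzyloxy)-5-(undec-10-en-1-yl)phenoxy]-3-(pent-4-en-1-yl)benzene
Conditions: CuI (10 mol%), picolinic acid (20 mol%), K3PO4 (2 equiv), DMSO, 90 °C, Ar
Reagents that add atoms: none
Why: Ullmann diaryl ether synthesis with the picolinic acid ligand tolerates electron-rich, di-ortho-substituted phenoxides, the aryl bromide is unhindered, and benzyl ethers and terminal alkenes are inert to copper iodide and phosphate base.

Step 6
Reactants: 12 1,5-bis(benzyloxy)-2-[3-(benzyloxy)-5-(undec-10-en-1-yl)phenoxy]-3-(pent-4-en-1-yl)benzene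
Product: 13 tri-O-benzyl macrocyclic alkene (20-membered ring, CH=CH between bridge carbons 10 and 11 counted from ring A)
Conditions: second-generation Grubbs catalyst RuCl2(=CHPh)(H2IMes)(PCy3) (2 × 5 mol%), 1,4-benzoquinone (10 mol%), CH2Cl2, 1 mM, 40 °C
Reagents that add atoms: none
Why: The ruthenium benzylidene should initiate at one of the two unhindered monosubstituted alkenes, and the resulting alkylidene captures the other through a ruthenacyclobutane ([2+2] then retro-[2+2]), joining C10 of the ring A chain to C4 of the ring B chain and expelling ethylene, whose loss drives the equilibrium. The closest known reaction type is macrocyclic ring-closing olefin metathesis as used for large carbocycles and cyclophanes. The single ring that closes is the 20-membered oxa-cyclophane ring, formed end to end with the new double bond inside the ring (endocyclic closure). No stereocentre is created, and the E/Z geometry of the alkene is irrelevant because step 7 saturates it. The step needs cyclisation to beat acyclic diene metathesis oligomerisation and alkene migration; this is secured by 1 mM dilution, the reversibility of oligomer metathesis, the ether oxygen that already hinges the ortho chain of ring B and the meta chain of ring A, and benzoquinone as a scavenger of ruthenium hydrides. Benzyl ethers and the diaryl ether are inert to the catalyst.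

Step 7
Reactants: 13 tri-O-benzyl macrocyclic alkene
Product: 14 target macrocycle CNP0173380.0
Conditions: H2 (1 atm), 10% Pd/C, EtOAc–EtOH, rt
Reagents that add atoms: none
Why: Heterogeneous catalytic hydrogenation should saturate the disubstituted alkene (both geometric isomers) and hydrogenolyse the three benzyl ethers in the same operation, while the diaryl ether C–O bonds are stable.

Compound list
1 | 3,5-bis(benzyloxy)benzyl bromide | BrCc1cc(OCc2ccccc2)cc(OCc2ccccc2)c1 | starting material
2 | 1,5-bis(benzyloxy)-2-bromo-3-(bromomethyl)benzene | BrCc1cc(OCc2ccccc2)cc(OCc2ccccc2)c1Br | intermediate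
3 | but-3-en-1-ylmagnesium bromide | C=CCC[Mg]Br | starting material
4 | 1,5-bis(benzyloxy)-2-bromo-3-(pent-4-en-1-yl)benzene | C=CCCCc1cc(OCc2ccccc2)cc(OCc2ccccc2)c1Br | intermediate
5 | [2,4-bis(benzyloxy)-6-(pent-4-en-1-yl)phenyl]lithium (not isolated) | C=CCCCc1cc(OCc2ccccc2)cc(OCc2ccccc2)c1[Li] | intermediate
6 | dimethyl [2,4-bis(benzyloxy)-6-(pent-4-en-1-yl)phenyl]boronate (not isolated) | C=CCCCc1cc(OCc2ccccc2)cc(OCc2ccccc2)c1B(OC)OC | intermediate
7 | 2,4-bis(benzyloxy)-6-(pent-4-en-1-yl)phenol | C=CCCCc1cc(OCc2ccccc2)cc(OCc2ccccc2)c1O | intermediate
8 | 1-(benzyloxy)-3,5-dibromobenzene | Brc1cc(Br)cc(OCc2ccccc2)c1 | starting material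
9 | 11-bromoundec-1-ene | C=CCCCCCCCCCBr | starting material
10 | undec-10-en-1-ylzinc bromide (not isolated) | C=CCCCCCCCCC[Zn]Br | intermediate
11 | 1-(benzyloxy)-3-bromo-5-(undec-10-en-1-yl)benzene | C=CCCCCCCCCCc1cc(Br)cc(OCc2ccccc2)c1 | intermediate
12 | 1,5-bis(benzyloxy)-2-[3-(benzyloxy)-5-(undec-10-en-1-yl)phenoxy]-3-(pent-4-en-1-yl)benzene | C=CCCCCCCCCCc1cc(OCc2ccccc2)cc(Oc2c(CCCC=C)cc(OCc3ccccc3)cc2OCc2ccccc2)c1 | intermediate
13 | tri-O-benzyl macrocyclic alkene, 20-membered ring, E isomer drawn (Z isomer expected alongside) | c12cc(OCc3ccccc3)cc(c1)CCCCCCCCC/C=C/CCCc1cc(OCc3ccccc3)cc(OCc3ccccc3)c1O2 | intermediate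
14 | target: 20-membered diaryl ether macrocycle with 3-hydroxy ring A, 2,4-dihydroxy ring B and a (CH2)14 bridge | Oc1cc2cc(c1)Oc1c(O)cc(O)cc1CCCCCCCCCCCCCC2 | target

Total step count: 7. Longest linear sequence: 6 (steps 1, 2, 3, 5, 6, 7).

Steps most likely to fail

Step 6 (ring-closing metathesis). Intermolecular metathesis could outrun ring closure and give oligomers, or ruthenium hydride species could migrate a terminal alkene before closure and lead to ring-contracted homologues. The fallback sets out from 12. Oxidative cleavage of both terminal alkenes (OsO4 cat., NaIO4, 2,6-lutidine, dioxane–H2O, rt; Lemieux–Johnson oxidation) should give the dialdehyde 10-{3-(benzyloxy)-5-[2,4-bis(benzyloxy)-6-(4-oxobutyl)phenoxy]phenyl}decanal F1. Intramolecular McMurry coupling with low-valent titanium (TiCl3(DME)1.5, Zn–Cu couple, DME, reflux, slow addition) should then close the same carbon–carbon bond as a double bond and come back to the route at 13.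

Step 5 (Ullmann ether coupling). Ligand exchange and C–O bond formation at copper may be sluggish with the di-ortho-substituted phenoxide, allowing reduction of the aryl bromide or oxidative degradation of the electron-rich phenol to compete. The fallback sets out from 11. Bromine–lithium exchange and borylation (n-BuLi, THF, −78 °C; B(OiPr)3; aqueous acid) should give [3-(benzyloxy)-5-(undec-10-en-1-yl)phenyl]boronic acid F2. Chan–Lam coupling of F2 with phenol 7 (Cu(OAc)2, pyridine, 4 Å molecular sieves, CH2Cl2, air, rt) proceeds at room temperature and is known to tolerate ortho-disubstituted phenols; it comes back to the route at 12.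

Step 4 (mono-Negishi coupling). Coupling at the second bromide may compete, and material may be lost in separating dibromide, monoalkyl and dialkyl arenes. The fallback sets out from 8. A single bromine–magnesium exchange (iPrMgCl·LiCl, THF, −15 °C to rt) stops after one exchange, because the arylmagnesium formed is deactivated, and should give [3-(benzyloxy)-5-bromophenyl]magnesium chloride F3. Copper-catalysed alkylation of F3 with 9 (Li2CuCl4 cat., THF–NMP, 0 °C to rt) comes back to the route at 11.

Further compounds
F1 | step 6 | 10-{3-(benzyloxy)-5-[2,4-bis(benzyloxy)-6-(4-oxobutyl)phenoxy]phenyl}decanal | O=CCCCCCCCCCc1cc(OCc2ccccc2)cc(Oc2c(CCCC=O)cc(OCc3ccccc3)cc2OCc2ccccc2)c1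
F2 | step 5 | [3-(benzyloxy)-5-(undec-10-en-1-yl)phenyl]boronic acid | C=CCCCCCCCCCc1cc(B(O)O)cc(OCc2ccccc2)c1
F3 | step 4 | [3-(benzyloxy)-5-bromophenyl]magnesium chloride | Cl[Mg]c1cc(Br)cc(OCc2ccccc2)c1
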